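**Retrosynthetic overview**

1. Target 19 ⇐ Mitsunobu inversion with double acetylation of the 2α-allylic alcohol 18 ⇐ enone 17 (face-selective 1,2-reduction) ⇐ removal of the C6 isopropenyl control group of 15.
2. Ring A (formed last, onto ring B): C4–C5 and C2–C3 bonds by an intramolecular crossed [2+2] photocycloaddition of enol methacrylate 12, then lactone methanolysis, retro-aldol and aldol condensation (C4 quaternary centre, C1=C10, C2 oxygen).
3. Ring B is bought as (R)-carvone: C8 by cuprate addition trans to the isopropenyl group, C9 by enolate alkylation trans to the C8 methyl with iodide 5.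
4. Side chain C11–C15 with the C13 stereocentre from (R)-citronellol by oxidative cleavage and iododecarboxylation.

Assumption: halimane numbering (C1–C20) is used for positions, α/β refer to the usual drawing with H-5 β, and (R)-(+)-citronellol and (R)-(−)-carvone are bought as single enantiomers.

**Step 1**
Reactants: 1 (R)-(+)-citronellol
Product: 2 (3R)-3,7-dimethyloct-6-en-1-yl acetate
Conditions: Ac2O, pyridine, DMAP (cat.), CH2Cl2, 0 °C → rt
Reagents that add atoms: acetic anhydride, CC(=O)OC(C)=O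
Why: DMAP-catalysed O-acetylation masks the primary alcohol for steps 2–7 (the acetate is cleaved in step 8 and reinstalled in step 11) and does not involve the bought C13 stereocentre.

**Step 2**
Reactants: 2 (3R)-3,7-dimethyloct-6-en-1-yl acetate
Product: 3 (4R)-6-acetoxy-4-methylhexanoic acid
Conditions: RuCl3·xH2O (2 mol %), NaIO4 (4 equiv), CCl4–MeCN–H2O (2:2:3), rt
Reagents that add atoms: sodium periodate, [Na+].[O-]I(=O)(=O)=O; water, O
Why: RuO4-catalysed (Sharpless) oxidative cleavage of the trisubstituted alkene gives the acid directly with loss of acetone and leaves the remote stereocentre untouched.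

**Step 3**
Reactants: 3 (4R)-6-acetoxy-4-methylhexanoic acid
Product: 5 (3S)-5-iodo-3-methylpentyl acetate, via acyl hypoiodite 4 (not isolated)
Conditions: PhI(OAc)2, I2, DCE, hν (W lamp), reflux
Reagents that add atoms: iodine, II
Why: Suárez photochemical Hunsdiecker-type iododecarboxylation, in which the acyl hypoiodite homolyses, loses CO2 and the primary radical abstracts iodine; the stereocentre is remote and its descriptor becomes S only through the CIP priorities.

**Step 4**
Reactants: 6 (R)-(−)-carvone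
Product: 8 trimethyl{[(3R,5R)-2,3-dimethyl-5-(prop-1-en-2-yl)cyclohex-1-en-1-yl]oxy}silane, via bromomagnesium enolate 7 (not isolated)
Conditions: MeMgBr, CuBr·SMe2 (5 mol %), TMSCl, THF, −78 °C; then Et3N
Reagents that add atoms: methylmagnesium bromide, C[Mg]Br; chlorotrimethylsilane, C[Si](C)(C)Cl
Why: copper-catalysed 1,4-addition with TMSCl trapping, in which the methyl group enters axially trans to the isopropenyl group of carvone (dr > 20:1) and sets C8 (R), while the enolate is fixed regiospecifically as the silyl enol ether.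

**Step 5**
Reactants: 8 trimethyl{[(3R,5R)-2,3-dimethyl-5-(prop-1-en-2-yl)cyclohex-1-en-1-yl]oxy}silane; 5 (3S)-5-iodo-3-methylpentyl acetate
Product: 10 (2S,3R,5R)-2-[(3R)-5-acetoxy-3-methylpentyl]-2,3-dimethyl-5-(prop-1-en-2-yl)cyclohexan-1-one, via lithium enolate 9 (not isolated)
Conditions: MeLi (1.0 equiv), THF, 0 °C; then 5, HMPA, −78 → 0 °C
Reagents that add atoms: none
Why: MeLi regenerates the regiodefined tetrasubstituted lithium enolate, whose SN2 alkylation occurs axially on the face anti to the pseudo-axial C8 methyl, so the side chain ends up trans to it and the C9 quaternary centre (S) is set.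

**Step 6**
Reactants: 10 (2S,3R,5R)-2-[(3R)-5-acetoxy-3-methylpentyl]-2,3-dimethyl-5-(prop-1-en-2-yl)cyclohexan-1-one
Product: 11 1-[(3S,4R,6S)-3-[(3R)-5-acetoxy-3-methylpentyl]-2-hydroxy-3,4-dimethyl-6-(prop-1-en-2-yl)cyclohex-1-en-1-yl]ethan-1-one (chelated enol of the 2-acetyl ketone)
Conditions: MgBr2·OEt2, i-Pr2NEt, 1-acetylbenzotriazole, CH2Cl2, rt
Reagents that add atoms: 1-acetyl-1H-benzotriazole, CC(=O)n1nnc2ccccc12
Why: soft-enolisation C-acylation (crossed Claisen-type, Coltart conditions) can only take place at C5 because C9 is quaternary, spares the acetate, and gives the chelated enol so that no new stereocentre arises.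

**Step 7**
Reactants: 11 1-[(3S,4R,6S)-3-[(3R)-5-acetoxy-3-methylpentyl]-2-hydroxy-3,4-dimethyl-6-(prop-1-en-2-yl)cyclohex-1-en-1-yl]ethan-1-one
Product: 12 (1Z)-1-[(3S,4R,6S)-3-[(3R)-5-acetoxy-3-methylpentyl]-3,4-dimethyl-2-oxo-6-(prop-1-en-2-yl)cyclohexylidene]ethyl 2-methylprop-2-enoate
Conditions: methacryloyl chloride, Et3N, DMAP (5 mol %), BHT, CH2Cl2, −20 → 0 °C
Reagents that add atoms: methacryloyl chloride, C=C(C)C(Cl)=O
Why: O-acylation of the enol is expected at the acetyl-derived oxygen because the ring oxygen is flanked by the quaternary C9, which gives the exocyclic enol ester (an E/Z mixture is equally usable, since the geometry is lost in the excited state).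

**Step 8**
Reactants: 12 (1Z)-1-[(3S,4R,6S)-3-[(3R)-5-acetoxy-3-methylpentyl]-3,4-dimethyl-2-oxo-6-(prop-1-en-2-yl)cyclohexylidene]ethyl 2-methylprop-2-enoate
Product: 15 methyl (1S,5S,6R,8R,8aS)-5-[(3R)-5-hydroxy-3-methylpentyl]-1,5,6-trimethyl-3-oxo-8-(prop-1-en-2-yl)-1,2,3,5,6,7,8,8a-octahydronaphthalene-1-carboxylate, via spiro lactone photoadduct 13 (not isolated), via diketo ester 14 (not isolated)
Conditions: hν (365 nm), thioxanthone (10 mol %), MeCN (0.01 M), 40 °C; then NaOMe (0.3 equiv), MeOH, 0 → 65 °C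
Reagents that add atoms: methanol, CO
Why: Proposed new method: a triplet-sensitised intramolecular crossed [2+2] photocycloaddition of a β-diketone enol methacrylate (closest known chemistry: the de Mayo reaction and the "rule of five" crossed [2+2] of 1,5-dienes), in which the triplet β-acyloxy enone adds through C2 to the methacrylate CH2 (five-membered lactone, two tertiary α-carbonyl radicals), the 1,4-diradical closes C4–C5 anti to the C6 isopropenyl group with the small lactone oxygen rather than CH2 next to C6 and so fixes C4 (S), and methoxide then opens the strained lactone to the methyl ester and a cyclobutanol alkoxide that undergoes retro-aldol cleavage, equilibration of C5 trans to the isopropenyl group (a modest thermodynamic preference, estimated at about 5:1, with the minor C5 epimer removed by chromatography) and aldol condensation onto C10.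

**Step 9**
Reactants: 15 methyl (1S,5S,6R,8R,8aS)-5-[(3R)-5-hydroxy-3-methylpentyl]-1,5,6-trimethyl-3-oxo-8-(prop-1-en-2-yl)-1,2,3,5,6,7,8,8a-octahydronaphthalene-1-carboxylate
Product: 17 methyl (1S,5S,6R,8aS)-5-[(3R)-5-hydroxy-3-methylpentyl]-1,5,6-trimethyl-3-oxo-1,2,3,5,6,7,8,8a-octahydronaphthalene-1-carboxylate, via methoxy hydroperoxide 16 (not isolated)
Conditions: O3 (1 equiv), MeOH, −78 °C; then FeSO4·7H2O, PhSH, −78 °C → rt
Reagents that add atoms: none
Why: Kwon-type hydrodealkenylation, in which ozone attacks the electron-rich 1,1-disubstituted alkene in preference to the enone, Fe(II) reduces the α-methoxy hydroperoxide to an alkoxy radical that β-fragments with loss of methyl acetate, and the C6 radical takes hydrogen from the thiol, so C6 becomes CH2 and no stereocentre is touched.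

**Step 10**
Reactants: 17 methyl (1S,5S,6R,8aS)-5-[(3R)-5-hydroxy-3-methylpentyl]-1,5,6-trimethyl-3-oxo-1,2,3,5,6,7,8,8a-octahydronaphthalene-1-carboxylate
Product: 18 methyl (1S,3S,5S,6R,8aS)-3-hydroxy-5-[(3R)-5-hydroxy-3-methylpentyl]-1,5,6-trimethyl-1,2,3,5,6,7,8,8a-octahydronaphthalene-1-carboxylate
Conditions: L-Selectride (2.5 equiv), THF, −78 °C; then H2O
Reagents that add atoms: none
Why: the bulky hydride adds 1,2 (the β-carbon C10 is fully substituted) from the β face, because the α face of the ring A envelope is blocked by the axial C4 methyl syn to C2, which gives the axial 2α-alcohol (2S) as in the L-Selectride reduction of 3,3,5-trimethylcyclohexanone.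

**Step 11**
Reactants: 18 methyl (1S,3S,5S,6R,8aS)-3-hydroxy-5-[(3R)-5-hydroxy-3-methylpentyl]-1,5,6-trimethyl-1,2,3,5,6,7,8,8a-octahydronaphthalene-1-carboxylate
Product: 19 methyl (1S,3R,5S,6R,8aS)-3-acetoxy-5-[(3R)-5-acetoxy-3-methylpentyl]-1,5,6-trimethyl-1,2,3,5,6,7,8,8a-octahydronaphthalene-1-carboxylate (CNP0209333.1)
Conditions: PPh3, DIAD, AcOH (4 equiv each), THF, 0 °C → rt
Reagents that add atoms: acetic acid, CC(=O)O
Why: double Mitsunobu esterification, in which the primary C15 alcohol is acetylated and the secondary allylic C2 oxyphosphonium is displaced by acetate in an SN2 reaction with inversion, giving the equatorial 2β-acetate (2R) cis to the C4 ester.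

**Compound list**

1 | (R)-(+)-citronellol, (3R)-3,7-dimethyloct-6-en-1-ol | CC(C)=CCC[C@@H](C)CCO | starting material
2 | (3R)-3,7-dimethyloct-6-en-1-yl acetate | CC(C)=CCC[C@@H](C)CCOC(C)=O | intermediate
3 | (4R)-6-acetoxy-4-methylhexanoic acid | OC(=O)CC[C@@H](C)CCOC(C)=O | intermediate
4 | (4R)-6-acetoxy-4-methylhexanoyl hypoiodite (not isolated) | IOC(=O)CC[C@@H](C)CCOC(C)=O | intermediate
5 | (3S)-5-iodo-3-methylpentyl acetate | ICC[C@@H](C)CCOC(C)=O | intermediate
6 | (R)-(−)-carvone | CC1=CC[C@@H](C(C)=C)CC1=O | starting material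
7 | bromomagnesium (3R,5R)-2,3-dimethyl-5-(prop-1-en-2-yl)cyclohex-1-en-1-olate (not isolated) | Br[Mg]OC1=C(C)[C@H](C)C[C@@H](C(C)=C)C1 | intermediate
8 | trimethyl{[(3R,5R)-2,3-dimethyl-5-(prop-1-en-2-yl)cyclohex-1-en-1-yl]oxy}silane | C[Si](C)(C)OC1=C(C)[C@H](C)C[C@@H](C(C)=C)C1 | intermediate
9 | lithium (3R,5R)-2,3-dimethyl-5-(prop-1-en-2-yl)cyclohex-1-en-1-olate (not isolated) | [Li]OC1=C(C)[C@H](C)C[C@@H](C(C)=C)C1 | intermediate
10 | (2S,3R,5R)-2-[(3R)-5-acetoxy-3-methylpentyl]-2,3-dimethyl-5-(prop-1-en-2-yl)cyclohexan-1-one (C8 and C9 methyls cis, side chain trans to them, isopropenyl trans to the C8 methyl) | O=C1[C@@](C)(CC[C@@H](C)CCOC(C)=O)[C@H](C)C[C@@H](C(C)=C)C1 | intermediate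
11 | 1-[(3S,4R,6S)-3-[(3R)-5-acetoxy-3-methylpentyl]-2-hydroxy-3,4-dimethyl-6-(prop-1-en-2-yl)cyclohex-1-en-1-yl]ethan-1-one (chelated enol) | CC(=O)C1=C(O)[C@@](C)(CC[C@@H](C)CCOC(C)=O)[C@H](C)C[C@H]1C(C)=C | intermediate
12 | (1Z)-1-[(3S,4R,6S)-3-[(3R)-5-acetoxy-3-methylpentyl]-3,4-dimethyl-2-oxo-6-(prop-1-en-2-yl)cyclohexylidene]ethyl 2-methylprop-2-enoate | C=C(C)C(=O)O/C(C)=C1\C(=O)[C@@](C)(CC[C@@H](C)CCOC(C)=O)[C@H](C)C[C@H]1C(C)=C | intermediate
13 | crossed [2+2] adduct (not isolated): 1',4'-dimethylspiro[cyclohexane-1,5'-[2]oxabicyclo[2.1.1]hexane]-2,3'-dione with the ring substituents of 10; C4–C5 bond anti to the isopropenyl group, lactone oxygen on the C6 side | O=C1[C@@](C)(CC[C@@H](C)CCOC(C)=O)[C@H](C)C[C@@H](C(C)=C)[C@@]12[C@]3(C)OC(=O)[C@@]2(C)C3 | intermediate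
14 | methyl (2S)-2-[(1R,3S,4R,6R)-3-[(3R)-5-hydroxy-3-methylpentyl]-3,4-dimethyl-2-oxo-6-(prop-1-en-2-yl)cyclohexyl]-2-methyl-4-oxopentanoate (not isolated) | O=C1[C@@](C)(CC[C@@H](C)CCO)[C@H](C)C[C@@H](C(C)=C)[C@@H]1[C@](C)(CC(C)=O)C(=O)OC | intermediate
15 | methyl (1S,5S,6R,8R,8aS)-5-[(3R)-5-hydroxy-3-methylpentyl]-1,5,6-trimethyl-3-oxo-8-(prop-1-en-2-yl)-1,2,3,5,6,7,8,8a-octahydronaphthalene-1-carboxylate | COC(=O)[C@@]1(C)CC(=O)C=C2[C@@H]1[C@H](C(C)=C)C[C@@H](C)[C@]2(C)CC[C@@H](C)CCO | intermediate
16 | methyl (1S,5S,6R,8R,8aS)-8-(1-hydroperoxy-1-methoxyethyl)-5-[(3R)-5-hydroxy-3-methylpentyl]-1,5,6-trimethyl-3-oxo-1,2,3,5,6,7,8,8a-octahydronaphthalene-1-carboxylate (not isolated, epimers at the peroxy carbon) | COC(=O)[C@@]1(C)CC(=O)C=C2[C@@H]1[C@H](C(C)(OC)OO)C[C@@H](C)[C@]2(C)CC[C@@H](C)CCO | intermediate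
17 | methyl (1S,5S,6R,8aS)-5-[(3R)-5-hydroxy-3-methylpentyl]-1,5,6-trimethyl-3-oxo-1,2,3,5,6,7,8,8a-octahydronaphthalene-1-carboxylate | COC(=O)[C@@]1(C)CC(=O)C=C2[C@@H]1CC[C@@H](C)[C@]2(C)CC[C@@H](C)CCO | intermediate
18 | methyl (1S,3S,5S,6R,8aS)-3-hydroxy-5-[(3R)-5-hydroxy-3-methylpentyl]-1,5,6-trimethyl-1,2,3,5,6,7,8,8a-octahydronaphthalene-1-carboxylate (2α-alcohol) | COC(=O)[C@@]1(C)C[C@H](O)C=C2[C@@H]1CC[C@@H](C)[C@]2(C)CC[C@@H](C)CCO | intermediate
19 | methyl (1S,3R,5S,6R,8aS)-3-acetoxy-5-[(3R)-5-acetoxy-3-methylpentyl]-1,5,6-trimethyl-1,2,3,5,6,7,8,8a-octahydronaphthalene-1-carboxylate; halimane numbering 2R,4S,5S,8R,9S,13R | COC(=O)[C@@]1(C)C[C@@H](OC(C)=O)C=C2[C@@H]1CC[C@@H](C)[C@]2(C)CC[C@@H](C)CCOC(C)=O | target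

**Step count and risks**

Total step count: 11 (three for the side-chain iodide, eight from carvone including the coupling). Longest linear sequence: 10 steps (1 → 2 → 3 → 5 → 10 → 11 → 12 → 15 → 17 → 18 → 19).

The three steps most likely to fail:

Step 8, the proposed photochemical cascade. The first C–C bond needs the minor E rotamer of the enol ester, the congested 1,4-diradical may revert or disproportionate instead of closing, and a photochemical acyl shift or prior acyl migration to the ring oxygen would divert material. The fallback uses the known intermolecular de Mayo reaction and sets out from 11. Irradiation (350 nm, MeCN) with excess methyl methacrylate gives, after spontaneous retro-aldol opening of the head-to-head cyclobutanol, methyl (2S)-2-[(1R,3S,4R,6R)-3-[(3R)-5-acetoxy-3-methylpentyl]-3,4-dimethyl-2-oxo-6-(prop-1-en-2-yl)cyclohexyl]-2-methyl-4-oxopentanoate F1 together with its C4 epimer, which is removed by chromatography because C4 is no longer relayed through a tether. NaOMe in MeOH then cleaves the acetate and closes ring A by aldol condensation, and the route is rejoined at 15.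

Step 5, the C9 quaternary centre. A hindered tetrasubstituted enolate meets an unactivated primary iodide, and O-alkylation or attack on the acetate can compete. The fallback changes the electrophile class and sets out from 5. Treatment with AgOTf (CH2Cl2, 0 °C) gives the primary triflate (3S)-3-methyl-5-{[(trifluoromethyl)sulfonyl]oxy}pentyl acetate F2, which alkylates lithium enolate 9 at −78 °C in THF without HMPA, and the route is rejoined at 10.

Step 11, the Mitsunobu reaction at a hindered axial allylic alcohol. Elimination to a diene, SN2' attack or acylation with retention can compete. The fallback replaces inversion by thermodynamic control and sets out from 17. Meerwein–Ponndorf–Verley reduction (Al(O-i-Pr)3, i-PrOH, reflux, equilibrating) gives the equatorial 2β-alcohol methyl (1S,3R,5S,6R,8aS)-3-hydroxy-5-[(3R)-5-hydroxy-3-methylpentyl]-1,5,6-trimethyl-1,2,3,5,6,7,8,8a-octahydronaphthalene-1-carboxylate F3, favoured because its 2α-epimer suffers a syn-axial OH/CH3 interaction. Ac2O, pyridine and DMAP then acetylate both hydroxyls with retention, and the route is rejoined at 19.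

**Further compounds**

F1 | step 8 | methyl (2S)-2-[(1R,3S,4R,6R)-3-[(3R)-5-acetoxy-3-methylpentyl]-3,4-dimethyl-2-oxo-6-(prop-1-en-2-yl)cyclohexyl]-2-methyl-4-oxopentanoate | O=C1[C@@](C)(CC[C@@H](C)CCOC(C)=O)[C@H](C)C[C@@H](C(C)=C)[C@@H]1[C@](C)(CC(C)=O)C(=O)OC
F2 | step 5 | (3S)-3-methyl-5-{[(trifluoromethyl)sulfonyl]oxy}pentyl acetate | FC(F)(F)S(=O)(=O)OCC[C@@H](C)CCOC(C)=O
F3 | step 11 | methyl (1S,3R,5S,6R,8aS)-3-hydroxy-5-[(3R)-5-hydroxy-3-methylpentyl]-1,5,6-trimethyl-1,2,3,5,6,7,8,8a-octahydronaphthalene-1-carboxylate | COC(=O)[C@@]1(C)C[C@@H](O)C=C2[C@@H]1CC[C@@H](C)[C@]2(C)CC[C@@H](C)CCO
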